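Temperature sets how fast the starting material opens to the intermediate, and time sets how long that opening runs, so the first thing to reckon for each flask is what is left of it at the asked time.

| flask | starting material | first nucleophile | second nucleophile | temperature | remark | time |
|---|---|---|---|---|---|---|
| amber | 0.57 M | 0.855 M | 0.30 M | −4 °C | run made earlier |  |
| grey | 0.57 M | 0.855 M | 0.45 M | 21 °C | run made earlier |  |
| spring | 0.57 M | 0.855 M | 0.598 M | 30 °C |  | 4.0 h |
| autumn | 0.57 M | 0.855 M | 0.598 M | 15 °C |  | 4.0 h |
| noon | 0.57 M | 0.855 M | 0.598 M | 0 °C |  | 4.0 h |
| dawn | 0.57 M | 0.855 M | 0.598 M | −15 °C |  | 4.0 h |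

| run | time / h | target / % | starting material / % |
|---|---|---|---|
| amber | 5.00 | 17.7 | 27.2 |
| amber | 8.00 | 18.8 | 10.9 |
| amber | 15.0 | 14.4 | 1.4 |
| grey | 1.33 | 2.9 | 1.9 |
| grey | 2.50 | 1.5 | 1.0 |
| grey | 4.00 | 0 | 1.0 |
| grey | 5.00 | 0 | 0 |

(each reading ± 1 percentage point)

- candidate steps: starting material -> intermediate; first nucleophile + intermediate -> target; second nucleophile + intermediate -> other capture product; intermediate -> solvolysis product; first nucleophile + target -> over-reaction product; second nucleophile -> decomposition product

- which flask leads in amount of target, in percent of the starting material charged ("all alike" within 1.5 percentage points) (spring / autumn / noon / dawn / all alike)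
- how much target is there at the end, in percent of the starting material charged: spring
- how much target is there at the end, in percent of the starting material charged: autumn
- how much target is there at the end, in percent of the starting material charged: noon
- how much target is there at the end, in percent of the starting material charged: dawn

Of the four flasks, noon stands nearest the amber run: 0 °C against −4 °C, with the same charges of starting material and first nucleophile, but about twice the second nucleophile. Neither nucleophile enters the candidate step that consumes the starting material, so the remainder of starting material in noon can be reckoned from amber with a correction for temperature; the target in noon is a further matter, since the second nucleophile also captures intermediate. The amber run holds 27.2% starting material at 5.00 h, which for a first-order loss, the rate-limiting step on the way to target, gives a constant k_a = 0.260 h⁻¹. The grey run's first reading, 1.9% at 1.33 h, gives k_g = 2.98 h⁻¹. That reading stands within two scatters of zero, so the true remainder there can be far smaller but hardly much larger, and k_g is a low value.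

Define the gain g = k_g/k_a, the factor on the constant across the span from amber to grey: g = 11.4, read as a low value. A flask at a fraction of that span has k_a times g to that fraction, and its remainder R is exp(−kt). Amber's constant gives R = 35.3% at 4.0 h, while noon gives 21.5%, so noon keeps less in that time. Dawn gives 70.0%, so noon converts 2.62 times as much as dawn, and dawn has to send that much larger a share of its intermediate to target to draw level.

The forecast puts spring at 0.1%, autumn at 2%, noon at 11% (7% to 15%) and dawn at 9.5% (6.5% to 13%): “Noon narrowly leads dawn.”

The flasks end with 0% target in spring, 2.30% in autumn, 13.2% in noon and 3.72% in dawn, so noon leads.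

    starting material → intermediate (k = 1.23 × 10⁻⁴ s⁻¹, Ea = 83.0 kJ mol⁻¹)
    first nucleophile + intermediate → target (k = 0.0302 M⁻¹ s⁻¹, Ea = 47.0 kJ mol⁻¹)
    second nucleophile + intermediate → other capture product (k = 0.115 M⁻¹ s⁻¹, Ea = 37.0 kJ mol⁻¹)
    intermediate → solvolysis product (k = 0.0400 s⁻¹, Ea = 78.0 kJ mol⁻¹)
    first nucleophile + target → over-reaction product (k = 3.46 × 10⁻⁵ M⁻¹ s⁻¹, Ea = 78.0 kJ mol⁻¹)
    second nucleophile → decomposition product (k = 6.87 × 10⁻⁸ s⁻¹, Ea = 104 kJ mol⁻¹)
    (constants at 0 °C)

Noon keeps 17.0% starting material, less than the reckoned 21.5%, and dawn keeps 80.9%, more than the reckoned 70.0%. The remainders of the two flasks thus stand further apart than g put them. Dawn holds 12.5% other capture product beside its 3.72% target, which stands below the forecast's 9.5%. The neighbour flask, spring's recipe at 5 °C, reckons by the same g to a remainder of 8.17%, and it holds 3.28% starting material and 11.2% target.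

The runs were generated by integration with made-up constants; the scatter is artificial.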